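**Retrosynthetic overview**
1. Target 19 ⇐ silyl ether 18. The azocine ring is closed last by inserting a two-carbon unit (vinylsulfonium 15) between N4–H and the C7 ester enolate of spiro amine 14 (N4–C5 and C6–C7).
2. 14 ⇐ ketonitrone 11 + methyl acrylate 12 (key step). SmI2 reverses the polarity of the nitrone carbon C20, which adds to the acrylate β-carbon (C20–C17); the samarium enolate formed then closes onto indole C2 (C16–C2), building the cyclohexane and the indoline quaternary centre.
3. 11 ⇐ aldonitrone 3 + 2-vinylindole diester 9 by the same nitrone polarity reversal (C20–C19), followed by re-oxidation to the nitrone.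
4. 3 ⇐ (S)-pyrrolidin-3-ol 1 (supplies C15); 9 ⇐ methyl indole-3-carboxylate 4.
5. Ring order: pyrrolidine and indole are bought; cyclohexane plus indoline in step 7; azocine in step 8.

Locants used: N1 carbamate nitrogen; C2 quaternary carbon on N1; C7 quaternary carbon bearing aryl and CO2Me; C6–C5 azocine CH2CH2 (C5 on N4); C20 quaternary carbon on N4; C15 carbinol carbon; C14–C3 other pyrrolidine CH2 groups; C16 CH–CO2Me; C17 CH2 between C16 and C20; C18–C19 CH2CH2 between C2 and C20. In these locants the target is 2R,7S,15S,16R,20R.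

Step 1
Reactants: 1 (S)-pyrrolidin-3-ol
Product: 2 (3S)-3-(tert-butyldimethylsilyloxy)pyrrolidine
Conditions: TBSCl (1.05 equiv), imidazole, CH2Cl2, 0 °C to rt
Reagents that add atoms: tert-butyldimethylsilyl chloride, CC(C)(C)[Si](C)(C)Cl
Why: Imidazole-promoted silyl ether formation is selective for oxygen because any N–Si bond is hydrolysed on aqueous work-up; the C15 stereocentre is untouched.

Step 2
Reactants: 2 (3S)-3-(tert-butyldimethylsilyloxy)pyrrolidine
Product: 3 (4S)-4-(tert-butyldimethylsilyloxy)-3,4-dihydro-2H-pyrrole 1-oxide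
Conditions: Na2WO4·2H2O (5 mol %), H2O2·urea (2.5 equiv), MeOH, 0 °C to rt
Reagents that add atoms: hydrogen peroxide–urea adduct, OO.NC(N)=O
Why: Tungstate-catalysed peroxide oxidation of a secondary amine to the nitrone (Murahashi oxidation) proceeds via the hydroxylamine; the C=N forms mainly toward the carbon next to the silyloxy-bearing centre (alkoxy-directed, minor regioisomer removed by chromatography) and the stereocentre is retained.

Step 3
Reactants: 4 methyl 1H-indole-3-carboxylate
Product: 5 dimethyl 1H-indole-1,3-dicarboxylate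
Conditions: NaH, ClCO2Me, THF, 0 °C
Reagents that add atoms: methyl chloroformate, COC(=O)Cl
Why: N-acylation of the indolyl sodium salt installs the N1 carbamate of the target, which also turns the indole C2=C3 bond into a conjugate acceptor for step 7.

Step 4
Reactants: 5 dimethyl 1H-indole-1,3-dicarboxylate; 6 vinyl bromide
Product: 9 dimethyl 2-ethenyl-1H-indole-1,3-dicarboxylate, via 2-chloromagnesio indole diester 7 (not isolated), via 2-chlorozincio indole diester 8 (not isolated)
Conditions: TMPMgCl·LiCl (TMP = 2,2,6,6-tetramethylpiperidide, 1.2 equiv), THF, −20 °C; ZnCl2 (1.3 equiv); then 6 (2 equiv), Pd(PPh3)4 (3 mol %), 50 °C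
Reagents that add atoms: none
Why: Directed metalation at C2 (flanked by carbamate and ester) with the hindered amide base tolerates both esters, and transmetalation to zinc followed by Negishi cross-coupling installs the vinyl group.

Step 5
Reactants: 3 (4S)-4-(tert-butyldimethylsilyloxy)-3,4-dihydro-2H-pyrrole 1-oxide; 9 dimethyl 2-ethenyl-1H-indole-1,3-dicarboxylate
Product: 10 dimethyl 2-{2-[(2R,3S)-3-(tert-butyldimethylsilyloxy)-1-hydroxypyrrolidin-2-yl]ethyl}-1H-indole-1,3-dicarboxylate
Conditions: SmI2 (2.5 equiv), H2O (8 equiv), THF, −78 °C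
Reagents that add atoms: none
Why: In this SmI2-mediated reductive nitrone–alkene cross-coupling, one-electron reduction makes the normally electrophilic nitrone carbon C20 nucleophilic, so it attacks the normally electrophilic terminal carbon C19 of the vinylogous acrylate anti to the silyloxy group (2,3-trans); protonation at C18 restores the indole.

Step 6
Reactants: 10 dimethyl 2-{2-[(2R,3S)-3-(tert-butyldimethylsilyloxy)-1-hydroxypyrrolidin-2-yl]ethyl}-1H-indole-1,3-dicarboxylate
Product: 11 dimethyl 2-{2-[(4S)-4-(tert-butyldimethylsilyloxy)-1-oxido-3,4-dihydro-2H-pyrrol-1-ium-5-yl]ethyl}-1H-indole-1,3-dicarboxylate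
Conditions: Na2WO4·2H2O (5 mol %), H2O2·urea (1.2 equiv), MeOH/CH2Cl2, 0 °C
Reagents that add atoms: none
Why: Tungstate-catalysed oxidation of the N,N-dialkylhydroxylamine to the nitrone is expected to give mainly the more substituted ketonitrone (C20=N), as with 2-alkyl cyclic amines; C15 is retained and the C20 centre is deliberately erased so that it can be rebuilt as a quaternary centre.

Step 7
Reactants: 11 dimethyl 2-{2-[(4S)-4-(tert-butyldimethylsilyloxy)-1-oxido-3,4-dihydro-2H-pyrrol-1-ium-5-yl]ethyl}-1H-indole-1,3-dicarboxylate; 12 methyl acrylate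
Product: 14 trimethyl 3''-(tert-butyldimethylsilyloxy)dispiro[indoline-2,1'-cyclohexane-4',2''-pyrrolidine]-1,2',3-tricarboxylate (C2/C16/C20/C15 as in 19; C7-H epimers), via N-hydroxy spirocycle 13 (not isolated)
Conditions: SmI2 (2.5 equiv), 12 (1.5 equiv), THF, −78 to −20 °C, no proton source; then H2O (20 equiv), SmI2 (3 equiv), rt
Reagents that add atoms: none
Why: Proposed new method: SmI2 reduces the ketonitrone to a nucleophilic C20 α-amino radical (samarium aminoxide) that adds to the β-carbon of 12 anti to the C15 silyloxy group (sets C20), the α-ester radical is reduced to a trivalent samarium enolate which, with no proton source present, adds 6-exo-trig to C2 of the N-acyl indole-3-carboxylate through a chair in which samarium bridges the aminoxide and enolate oxygens (C16 ester cis to N4) and the indole presents C7 equatorially on that same face (C7 cis to N4, sets C2 and C16), and the later SmI2/H2O charge cleaves the N–O bond and destroys residual acrylate; the closest known reactions are the SmI2 nitrone–acrylate reductive coupling and SmI2 ketyl–indole dearomatising cyclisations with enolate formation at the indole 3-position.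

Step 8
Reactants: 14 trimethyl 3''-(tert-butyldimethylsilyloxy)dispiro[indoline-2,1'-cyclohexane-4',2''-pyrrolidine]-1,2',3-tricarboxylate; 15 diphenyl(vinyl)sulfonium trifluoromethanesulfonate
Product: 18 15-O-(tert-butyldimethylsilyl) ether of target 19, via aminoethylsulfonium triflate 16 (not isolated), via spiro-aziridinium triflate 17 (not isolated)
Conditions: 15 (1.2 equiv), CH2Cl2, 0 °C to rt; then KN(SiMe3)2 (1.2 equiv), THF, −78 to 0 °C
Reagents that add atoms: none
Why: In this vinylsulfonium annulation the hindered amine adds to the vinylsulfonium salt, the β-amino sulfonium collapses to the aziridinium ion, and the C7 ester enolate (the most acidic C–H, so C16 is not epimerised) opens it to close the eight-membered ring; this is possible only because N4 and C7 are cis, and C6 enters on the enolate face syn to C16 because the other face would force the C7 and C16 ester groups to eclipse across C2 (sets C7).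

Step 9
Reactants: 18 15-O-(tert-butyldimethylsilyl) ether of target 19
Product: 19 target CNP0144467.1
Conditions: HF·pyridine, THF, 0 °C to rt
Reagents that add atoms: none
Why: Fluoride cleavage of the secondary silyl ether leaves the two methyl esters, the methyl carbamate and the tertiary amine untouched and changes no stereocentre.

**Compound list**
1 | (S)-pyrrolidin-3-ol | O[C@H]1CCNC1 | starting material
2 | (3S)-3-(tert-butyldimethylsilyloxy)pyrrolidine | CC(C)(C)[Si](C)(C)O[C@H]1CCNC1 | intermediate
3 | (4S)-4-(tert-butyldimethylsilyloxy)-3,4-dihydro-2H-pyrrole 1-oxide (cyclic aldonitrone) | [O-][N+]1=C[C@@H](O[Si](C)(C)C(C)(C)C)CC1 | intermediate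
4 | methyl 1H-indole-3-carboxylate | COC(=O)c1c[nH]c2ccccc12 | starting material
5 | dimethyl 1H-indole-1,3-dicarboxylate | COC(=O)c1cn(C(=O)OC)c2ccccc12 | intermediate
6 | vinyl bromide | C=CBr | starting material
7 | 2-chloromagnesio indole diester (not isolated) | COC(=O)c1c([Mg]Cl)n(C(=O)OC)c2ccccc12 | intermediate
8 | 2-chlorozincio indole diester (not isolated) | COC(=O)c1c([Zn]Cl)n(C(=O)OC)c2ccccc12 | intermediate
9 | dimethyl 2-ethenyl-1H-indole-1,3-dicarboxylate | C=Cc1c(C(=O)OC)c2ccccc2n1C(=O)OC | intermediate
10 | dimethyl 2-{2-[(2R,3S)-3-(tert-butyldimethylsilyloxy)-1-hydroxypyrrolidin-2-yl]ethyl}-1H-indole-1,3-dicarboxylate (2,3-trans) | ON1CC[C@H](O[Si](C)(C)C(C)(C)C)[C@H]1CCc1c(C(=O)OC)c2ccccc2n1C(=O)OC | intermediate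
11 | dimethyl 2-{2-[(4S)-4-(tert-butyldimethylsilyloxy)-1-oxido-3,4-dihydro-2H-pyrrol-1-ium-5-yl]ethyl}-1H-indole-1,3-dicarboxylate (cyclic ketonitrone) | [O-][N+]1=C(CCc2c(C(=O)OC)c3ccccc3n2C(=O)OC)[C@@H](O[Si](C)(C)C(C)(C)C)CC1 | intermediate
12 | methyl acrylate | C=CC(=O)OC | starting material
13 | N-hydroxy spirocycle: 1''-hydroxy derivative of 14 (not isolated; C7-H epimers) | COC(=O)[C@@H]1C[C@@]2(CC[C@@]13N(C(=O)OC)c4ccccc4C3C(=O)OC)N(O)CC[C@@H]2O[Si](C)(C)C(C)(C)C | intermediate
14 | trimethyl 3''-(tert-butyldimethylsilyloxy)dispiro[indoline-2,1'-cyclohexane-4',2''-pyrrolidine]-1,2',3-tricarboxylate; C7 side, C16 ester and N4 on one face of the cyclohexane, C19 cis to the silyloxy group; C7-H epimers | COC(=O)[C@@H]1C[C@@]2(CC[C@@]13N(C(=O)OC)c4ccccc4C3C(=O)OC)NCC[C@@H]2O[Si](C)(C)C(C)(C)C | intermediate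
15 | diphenyl(vinyl)sulfonium trifluoromethanesulfonate | C=C[S+](c1ccccc1)c1ccccc1.[O-]S(=O)(=O)C(F)(F)F | starting material
16 | aminoethylsulfonium triflate: N4-[2-(diphenylsulfonio)ethyl] derivative of 14 (not isolated) | COC(=O)[C@@H]1C[C@@]2(CC[C@@]13N(C(=O)OC)c4ccccc4C3C(=O)OC)N(CC[S+](c5ccccc5)c5ccccc5)CC[C@@H]2O[Si](C)(C)C(C)(C)C.[O-]S(=O)(=O)C(F)(F)F | intermediate
17 | spiro-aziridinium triflate at N4 of 14 (not isolated) | COC(=O)[C@@H]1C[C@@]2(CC[C@@]13N(C(=O)OC)c4ccccc4C3C(=O)OC)[N+]5(CC5)CC[C@@H]2O[Si](C)(C)C(C)(C)C.[O-]S(=O)(=O)C(F)(F)F | intermediate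
18 | 15-O-(tert-butyldimethylsilyl) ether of 19 | COC(=O)[C@@H]1C[C@@]23CC[C@@]14N(C(=O)OC)c1ccccc1[C@@]4(C(=O)OC)CCN2CC[C@@H]3O[Si](C)(C)C(C)(C)C | intermediate
19 | CNP0144467.1: N1-methoxycarbonyl indoline whose C2 and C7 are part of a 2-azabicyclo[4.2.2]decane (C7-CO2Me, C16-CO2Me) with the 15-hydroxypyrrolidine fused at N4–C20; 2R,7S,15S,16R,20R | COC(=O)[C@@H]1C[C@@]23CC[C@@]14N(C(=O)OC)c1ccccc1[C@@]4(C(=O)OC)CCN2CC[C@@H]3O | target

**Totals**
Total step count: 9. Longest linear sequence: 7 steps (1 → 2 → 3 → 10 → 11 → 14 → 18 → 19; steps 1, 2, 5, 6, 7, 8, 9).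

**Three steps most likely to fail**

Step 7 (radical addition / enolate ring closure). The samarium enolate may be protonated or transfer a proton before it attacks the poorly electrophilic indole C2, or it may close with the wrong sense at C2. The fallback sets out from 11 and comes back at 14. The SmI2 coupling with 12 is run at −78 °C and quenched with Me3SiCl, so the enolate is captured regiospecifically as the ketene silyl acetal F1 (the N–O oxygen is silylated as well). F1 is then cyclised under Lewis-acid catalysis (Me3SiOTf or Sc(OTf)3, CH2Cl2, −40 °C; a Mukaiyama–Michael addition to the acid-activated indole ester through an open transition state). Aqueous work-up gives 13, and Zn/AcOH cleaves the N–O bond to give 14.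

Step 5 (nitrone coupling with the vinylindole). The vinylogous acceptor is untested in this coupling and may be reduced or dimerised by SmI2 instead. The fallback sets out from 3 (with the partner made from 5) and comes back at 10, replacing the reductive coupling by polar addition and cross-coupling. Ethynylmagnesium bromide adds to 3 anti to the silyloxy group to give the ethynyl hydroxylamine F2. The magnesiated indole 7 from 5 is quenched with I2 to give the 2-iodoindole diester F3. Sonogashira coupling (Pd(PPh3)2Cl2, CuI, Et3N) joins them to the alkyne F4, and hydrogenation of the triple bond (H2, Pd/C, EtOAc) gives 10.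

Step 8 (azocine closure). Eight-membered ring formation by enolate alkylation may be slow, and β-elimination of the carbamate nitrogen or the wrong facial choice at C7 may compete. The fallback sets out from 14 and comes back at 18, using acylation, alkylation and reduction instead of the sulfonium annulation. Chloroacetyl chloride/Et3N gives the chloroacetamide F5. KN(SiMe3)2 (THF, −78 to 0 °C) then closes the ring by enolate alkylation with the more reactive α-halo amide, whose planar nitrogen holds the chain in the pyrrolidine plane, to give the eight-membered lactam F6. Chemoselective amide reduction (Zn(OAc)2 10 mol %, (EtO)3SiH, THF, 40 °C), which spares esters and the carbamate, gives 18.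

Further compounds
F1 | step 7 | ketene silyl acetal of the open-chain adduct: methyl trimethylsilyl ketene acetal at C16, N4–O–SiMe3, C17 trans to the C15 silyloxy group | COC(O[Si](C)(C)C)=CC[C@@]1(CCc2c(C(=O)OC)c3ccccc3n2C(=O)OC)N(O[Si](C)(C)C)CC[C@@H]1O[Si](C)(C)C(C)(C)C
F2 | step 5 | (2R,3S)-3-(tert-butyldimethylsilyloxy)-2-ethynylpyrrolidin-1-ol | ON1CC[C@H](O[Si](C)(C)C(C)(C)C)[C@H]1C#C
F3 | step 5 | dimethyl 2-iodo-1H-indole-1,3-dicarboxylate | COC(=O)c1c(I)n(C(=O)OC)c2ccccc12
F4 | step 5 | dimethyl 2-{[(2R,3S)-3-(tert-butyldimethylsilyloxy)-1-hydroxypyrrolidin-2-yl]ethynyl}-1H-indole-1,3-dicarboxylate | ON1CC[C@H](O[Si](C)(C)C(C)(C)C)[C@H]1C#Cc1c(C(=O)OC)c2ccccc2n1C(=O)OC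
F5 | step 8 | N4-chloroacetyl derivative of 14 | COC(=O)[C@@H]1C[C@@]2(CC[C@@]13N(C(=O)OC)c4ccccc4C3C(=O)OC)N(C(=O)CCl)CC[C@@H]2O[Si](C)(C)C(C)(C)C
F6 | step 8 | C5-oxo (eight-membered lactam) analogue of 18 | COC(=O)[C@@H]1C[C@@]23CC[C@@]14N(C(=O)OC)c1ccccc1[C@@]4(C(=O)OC)CC(=O)N2CC[C@@H]3O[Si](C)(C)C(C)(C)C
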